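**Overview**

- Retrosynthetic cuts, in order: (a) the four O–alkyl bonds of the last intermediate, namely two methyl ethers and the two O–C bonds of a temporary anti-pentane-2,4-diyl bridge between O4' and O7''; (b) the C3'–C8'' biaryl bond inside the resulting nine-membered ring; (c) the two bridge ether bonds, now as fragment unions; (d) the C8''–I, C3'–I and one O–CH3 bond, back to formononetin, daidzein and anti-pentane-2,4-diol.
- Enabling feature: the 4'-hydroxyl on ring B of one daidzein unit and the 7''-hydroxyl on ring A of the other sit ortho to the two axis carbons C3' and C8'', so the target is a 2,2'-biaryldiol. Each of these native phenols can steer iodination to its own axis carbon and can anchor one end of a chiral 1,3-diol.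
- Forward: both chromone bicycles and both pendant aryl rings are bought intact. Each half is iodinated next to its single free phenol, the halves are tied through the diol by two Mitsunobu etherifications, the nine-membered dioxa ring (the only ring made) is closed by intramolecular Ullmann coupling, and BBr3 strips bridge and methyl groups.
- Stereochemistry: the C3'–C8'' axis is the only stereogenic element of the target. Its sense is dictated by the two ether carbons of the bridge, which arise from the chiral diol through two invertive Mitsunobu reactions, and the axis is not touched when the bridge is removed.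

Key step: step 6

Remark: the SMILES strings cannot show the biaryl axis, so its sense is given in the names; the free tetraphenol is assumed to hold its axis at room temperature.

**Route**

Step 1
Reactants: 1 formononetin (7-hydroxy-3-(4-methoxyphenyl)chromen-4-one)
Product: 2 8-iodoformononetin (7-hydroxy-8-iodo-3-(4-methoxyphenyl)chromen-4-one)
Conditions: NIS (1.05 equiv), DMF, 0 °C to rt, dark
Reagents that add atoms: N-iodosuccinimide, O=C1CCC(=O)N1I
Why: Electrophilic aromatic iodination ortho to the free 7-hydroxyl should go to C8, the carbon flanked by O7 and the ring oxygen and favoured by the bond fixation of the benzopyranone (as in 7-hydroxycoumarins and 7-hydroxyflavones), while the anisole ring is too weakly activated to compete in the absence of acid.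

Step 2
Reactants: 3 daidzein (7-hydroxy-3-(4-hydroxyphenyl)chromen-4-one)
Product: 4 7-O-methyldaidzein (isoformononetin, 3-(4-hydroxyphenyl)-7-methoxychromen-4-one)
Conditions: MeI (1.05 equiv), K2CO3 (1.0 equiv), DMF, rt
Reagents that add atoms: iodomethane, CI
Why: Williamson etherification in which the 7-hydroxyl, para to the C4 carbonyl and therefore a vinylogous carboxylic acid markedly more acidic than the 4'-hydroxyl, should be the one deprotonated by a single equivalent of base and hence the one methylated.

Step 3
Reactants: 4 7-O-methyldaidzein
Product: 5 3'-iodo-7-O-methyldaidzein (3-(4-hydroxy-3-iodophenyl)-7-methoxychromen-4-one)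
Conditions: NIS (1.0 equiv), TsOH·H2O (10 mol %), MeCN/DMF, 0 °C to rt
Reagents that add atoms: N-iodosuccinimide, O=C1CCC(=O)N1I
Why: Acid-promoted electrophilic aromatic iodination of the only free phenol, whose para position is blocked and whose two ortho positions (C3', C5') are equivalent, should give the mono-ortho-iodide, since ring A is activated only by an ether, is deactivated by the carbonyl, and one equivalent of reagent limits formation of the 3',5'-diiodide.

Step 4
Reactants: 2 8-iodoformononetin; 6 anti-pentane-2,4-diol (4 equiv, the enantiomer that gives the target's axis in step 6)
Product: 7 8-iodoformononetin 7-O-(syn-4-hydroxypentan-2-yl) ether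
Conditions: PPh3 (1.3 equiv), DIAD (1.3 equiv), THF, 0 °C to rt
Reagents that add atoms: none
Why: Mitsunobu etherification in which the acidic 7-phenol protonates the betaine and then displaces the oxyphosphonium group at one of the two equivalent carbinols with inversion, the excess of diol suppressing reaction at the second hydroxyl, which keeps its configuration.

Step 5
Reactants: 7 mono-ether of step 4; 5 3'-iodo-7-O-methyldaidzein (1.2 equiv)
Product: 8 anti-pentane-2,4-diyl bis-ether joining O7 of the 8-iodoformononetin unit to O4' of the 3'-iodo-7-O-methyldaidzein unit (diiodide)
Conditions: PPh3 (1.5 equiv), DIAD (1.5 equiv), THF, 0 °C to rt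
Reagents that add atoms: none
Why: A second Mitsunobu etherification, now with the 3'-iodo-4'-phenol as the acid partner, should invert the remaining carbinol by SN2 displacement so that both ether carbons of the bridge have the same configuration.

Step 6
Reactants: 8 tethered diiodide
Product: 9 (M)-configured, anti-pentane-2,4-diyl-bridged 3',8''-biisoflavone (the 7,4'''-di-O-methyl ether of the target with O4' and O7'' joined by the bridge in a nine-membered 1,5-dioxa ring)
Conditions: activated Cu powder (zerovalent copper, 15 equiv), DMF, 130 °C, 0.005 M, Ar
Reagents that add atoms: none
Why: Zerovalent copper inserts into one aryl C–I bond (the electron-poor C8''–I of the chromone is expected to go first), the arylcopper species (monovalent copper) takes up the second C–I bond held beside it by the bridge, and reductive elimination from the diarylcopper intermediate (trivalent copper) forges the C3'–C8'' bond; the closest known reaction type is the intramolecular Ullmann biaryl coupling of bis(2-iodoaryl) ethers of pentane-2,4-diol. The one ring that closes is the nine-membered dioxa ring (two ether oxygens, three bridge carbons, four aryl carbons), and it closes by C–C bond formation between the two iodinated aryl carbons, each ortho to a bridge oxygen. No stereocentre is created, but the new stereogenic axis is controlled by the two ether carbons: the ring can form only through the conformer with both methyl groups turned outward, in which both O–C–C–C torsions of the bridge are gauche in the same sense, and the diol enantiomer is chosen so that this forces a positive O–C4'–C3'–C8''–C7''–O torsion, which is the (M) axis because C4' and C8a'' are the ranking ortho atoms. The opposite helix would have to turn a methyl group inward against the oxygen-bearing carbon of the other arene (a syn-pentane contact), so a single atropisomer is expected. The step also needs cross- rather than homo-coupling and the correct pair of carbons, and both are secured by the bridge together with the placement of the iodides, with high dilution holding back intermolecular coupling. The chromone carbonyls, the C2–C3 enol ether bonds and the aryl and alkyl ethers should be inert to copper metal in DMF.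

Step 7
Reactants: 9 bridged biisoflavone
Product: 10 (M)-bisoflavolin C ((M)-7,4',7'',4'''-tetrahydroxy-3',8''-biisoflavone)
Conditions: BBr3 (12 equiv), CH2Cl2, −78 °C to rt; then ice-water, 0 °C
Reagents that add atoms: none
Why: Lewis-acid ether cleavage in which bromide attacks the boron-activated methyl and secondary alkyl carbons should cut all four O–alkyl bonds on the alkyl side, leaving the aryl–O bonds, the chromones and the biaryl axis untouched, and keeping the mixture at or below room temperature guards the configuration of the freed axis.

**Compound list**

1 | formononetin (7-hydroxy-3-(4-methoxyphenyl)chromen-4-one) | O=c1c(-c2ccc(OC)cc2)coc2cc(O)ccc12 | starting material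
2 | 8-iodoformononetin | O=c1c(-c2ccc(OC)cc2)coc2c(I)c(O)ccc12 | intermediate
3 | daidzein | O=c1c(-c2ccc(O)cc2)coc2cc(O)ccc12 | starting material
4 | 7-O-methyldaidzein (isoformononetin) | O=c1c(-c2ccc(O)cc2)coc2cc(OC)ccc12 | intermediate
5 | 3'-iodo-7-O-methyldaidzein | O=c1c(-c2ccc(O)c(I)c2)coc2cc(OC)ccc12 | intermediate
6 | anti-pentane-2,4-diol (single enantiomer; configuration of the diol unit not encoded in the SMILES, here or in its derivatives) | CC(O)CC(C)O | starting material
7 | 8-iodoformononetin 7-O-(syn-4-hydroxypentan-2-yl) ether | CC(Oc1ccc2c(=O)c(-c3ccc(OC)cc3)coc2c1I)CC(C)O | intermediate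
8 | anti-pentane-2,4-diyl bis-ether of 8-iodoformononetin (O7) and 3'-iodo-7-O-methyldaidzein (O4') | CC(Oc1ccc2c(=O)c(-c3ccc(OC)cc3)coc2c1I)CC(C)Oc1ccc(cc1I)-c1coc2cc(OC)ccc2c1=O | intermediate
9 | (M)-axis, anti-pentane-2,4-diyl-bridged 7,4'''-di-O-methyl-3',8''-biisoflavone (nine-membered dioxa ring) | CC1CC(C)Oc2ccc(cc2-c2c(O1)ccc3c(=O)c(-c4ccc(OC)cc4)coc23)-c1coc2cc(OC)ccc2c1=O | intermediate
10 | (M)-bisoflavolin C | O=c1c(-c2ccc(O)c(-c3c(O)ccc4c(=O)c(-c5ccc(O)cc5)coc34)c2)coc2cc(O)ccc12 | target

**Step count**

Total steps: 7. Longest linear sequence: 5 steps (1 → 2 → 7 → 8 → 9 → 10; equally 3 → 4 → 5 → 8 → 9 → 10).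

**Steps most likely to fail**

Step 6 (key ring closure). Iodine may be lost by reduction on the hot copper surface faster than the nine-membered ring closes, or the aryl metal species may couple between molecules to give oligomers. The fallback reverses the order of bond formation: the biaryl bond is made first between two molecules and the ring is closed afterwards through the second C–O bond of the bridge. It sets out from 5 and 7. Miyaura borylation of 5 (B2pin2, KOAc, PdCl2(dppf), dioxane, 85 °C) should give 7-O-methyldaidzein 3'-boronic acid pinacol ester F1. Suzuki–Miyaura coupling of F1 with the aryl iodide 7 (Pd(OAc)2, SPhos, K3PO4, dioxane/water, 80 °C) should give the open 3',8''-biaryl with a free 4'-hydroxyl and the free carbinol on the O7'' side chain F2. Intramolecular Mitsunobu etherification of F2 at high dilution (PPh3, DIAD, toluene, rt to 60 °C) then closes the nine-membered ring with inversion to the anti bridge (as the enantiomer that gives the required axis) and comes back to the route at 9. The axis of F2 carries only hydroxy and alkoxy ortho groups and should still rotate on warming, so the rotamer that can place both methyl groups outward is the one expected to cyclise and is replenished from the other.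

Step 5 (second etherification). The activated secondary carbinol may eliminate to an alkene, or the crowded oxyphosphonium group may not be displaced by the only moderately acidic iodophenol, so that the hydrazide is alkylated instead. The fallback replaces the redox condensation by sulfonate activation and phenoxide displacement. It sets out from 7. Mesylation (MsCl, Et3N, CH2Cl2, 0 °C) should give syn-4-{[8-iodo-3-(4-methoxyphenyl)-4-oxochromen-7-yl]oxy}pentan-2-yl methanesulfonate F3 with the carbinol configuration retained. SN2 displacement by the caesium phenoxide of 5 (Cs2CO3, DMF, 50–60 °C) should then invert that carbon and return to the route at 8.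

Step 4 (first etherification). Both hydroxyls of the diol may be etherified, and the delocalised, weakly nucleophilic 7-phenoxide may attack the oxyphosphonium intermediate too slowly, letting dehydration of the diol take over. The fallback uses a cyclic sulfate as a mono-electrophile that cannot alkylate twice. It sets out from 6 and 2. Treatment of 6 with SOCl2 (CH2Cl2, 0 °C) should give trans-4,6-dimethyl-1,3,2-dioxathiane 2-oxide F4, and oxidation (RuCl3 cat., NaIO4, MeCN/water) should give trans-4,6-dimethyl-1,3,2-dioxathiane 2,2-dioxide F5. Ring opening of F5 by the caesium phenoxide of 2 (Cs2CO3, DMF, 60 °C) with inversion at the attacked carbon should give caesium syn-4-{[8-iodo-3-(4-methoxyphenyl)-4-oxochromen-7-yl]oxy}pentan-2-yl sulfate F6. Hydrolysis of the sulfate monoester (cat. H2SO4, wet THF, rt), with retention at that carbon, returns to the route at 7.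

**Further compounds**

F1 | step 6 | 7-O-methyldaidzein 3'-boronic acid pinacol ester (3-[4-hydroxy-3-(4,4,5,5-tetramethyl-1,3,2-dioxaborolan-2-yl)phenyl]-7-methoxychromen-4-one) | O=c1c(-c2ccc(O)c(B3OC(C)(C)C(C)(C)O3)c2)coc2cc(OC)ccc12
F2 | step 6 | open 3',8''-biaryl: 7,4'''-di-O-methyl ether of the target with a syn-4-hydroxypentan-2-yl group on O7'' and a free 4'-hydroxyl | CC(Oc1ccc2c(=O)c(-c3ccc(OC)cc3)coc2c1-c1cc(-c3coc4cc(OC)ccc4c3=O)ccc1O)CC(C)O
F3 | step 5 | syn-4-{[8-iodo-3-(4-methoxyphenyl)-4-oxochromen-7-yl]oxy}pentan-2-yl methanesulfonate | CC(Oc1ccc2c(=O)c(-c3ccc(OC)cc3)coc2c1I)CC(C)OS(C)(=O)=O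
F4 | step 4 | trans-4,6-dimethyl-1,3,2-dioxathiane 2-oxide | CC1CC(C)OS(=O)O1
F5 | step 4 | trans-4,6-dimethyl-1,3,2-dioxathiane 2,2-dioxide | CC1CC(C)OS(=O)(=O)O1
F6 | step 4 | caesium syn-4-{[8-iodo-3-(4-methoxyphenyl)-4-oxochromen-7-yl]oxy}pentan-2-yl sulfate | CC(Oc1ccc2c(=O)c(-c3ccc(OC)cc3)coc2c1I)CC(C)OS(=O)(=O)[O-].[Cs+]
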